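**Retrosynthetic overview**

- Target ⇐ its 3'-O-MOM ether ⇐ (one flask) a 7-methyl-2H,5H-pyrano[4,3-b]pyran-5-one that already carries the prenyl group and the dimethylpyran ring + methyl 3-(methoxymethoxy)benzoate. The C6–C(=O)Ar bond is made by Claisen acylation of the C7-methyl anion; the C5–C6 ring bond follows by Claisen closure once methoxide opens the lactone (pyranone → acylphloroglucinol).
- Enabling feature: benzene ring A of the chromene bears oxygen on C5, C7 and C8a, with the aroyl carbon on C6 between C5–OH and C7–OH. This is the pattern of a Claisen-folded tetraketide, so C6 is a former chain-terminal methyl carbon, C5 can be a lactone carbonyl tied to the C7 oxygen (2-pyranone), and the C8a carbonyl can be masked as the enol ether of the dimethylpyran ring (O1).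
- Pyranopyranone ⇐ 4-hydroxy-6-methyl-5-prenyl-2-pyranone + 3-methylbut-2-enal (Knoevenagel/oxa-6π). Pyranone ⇐ methyl 4-prenyl-3,5-dioxohexanoate ⇐ 3-prenylacetylacetone dianion + dimethyl carbonate ⇐ acetylacetone + prenyl bromide.
- Ring order: 2-pyranone (step 3), 2,2-dimethyl-2H-pyran (step 4), benzene ring A last (step 6, at the expense of the pyranone ring). The 3-hydroxyphenyl ring is bought as methyl 3-hydroxybenzoate.

Key step: step 6

Remark: the target has no stereocentre and no stereogenic double bond (the ring alkene is cis by constraint), so no step has to control configuration. Compounds 10 and 11 are written as neutral keto forms although they exist as metal enolates in the flask.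

**Route**

Step 1
Reactants: 1 pentane-2,4-dione (acetylacetone); 2 1-bromo-3-methylbut-2-ene (prenyl bromide)
Product: 3 3-(3-methylbut-2-en-1-yl)pentane-2,4-dione
Conditions: 1 (1.5 equiv), K2CO3, acetone, reflux
Reagents that add atoms: none
Why: SN2 C-alkylation of the doubly stabilised acetylacetone enolate by an allylic bromide should give the mono-C-prenyl diketone, the excess of 1 holding back dialkylation.

Step 2
Reactants: 3 3-(3-methylbut-2-en-1-yl)pentane-2,4-dione
Product: 4 methyl 4-acetyl-7-methyl-3-oxooct-6-enoate
Conditions: LDA (3.1 equiv), THF, −78 → 0 °C; (MeO)2CO, −78 → −20 °C; cold 1 M HCl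
Reagents that add atoms: dimethyl carbonate, COC(=O)OC
Why: The 1,3-dianion of the β-diketone (methine first, then a terminal methyl) should react at its more basic terminal carbanion with the carbonate in a Claisen-type C-acylation; the two methyl groups of 3 are equivalent, so only one diketo ester can form, and the third equivalent of base covers the acidic product.

Step 3
Reactants: 4 methyl 4-acetyl-7-methyl-3-oxooct-6-enoate
Product: 5 4-hydroxy-6-methyl-5-(3-methylbut-2-en-1-yl)-2H-pyran-2-one
Conditions: DBU (1.5 equiv), toluene, 110 °C; cold dilute HCl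
Reagents that add atoms: none
Why: Under DBU the enol oxygen of the acetyl group should add to the methyl ester with loss of methanol (6-exo-trig lactonisation), the standard cyclisation of 3,5-dioxo esters to 4-hydroxy-2-pyranones, while the weakly acidic methyl group does not compete for carbocycle formation.

Step 4
Reactants: 5 4-hydroxy-6-methyl-5-(3-methylbut-2-en-1-yl)-2H-pyran-2-one; 6 3-methylbut-2-enal
Product: 7 2,2,7-trimethyl-8-(3-methylbut-2-en-1-yl)-2H,5H-pyrano[4,3-b]pyran-5-one
Conditions: ethylenediammonium diacetate (10 mol %), EtOAc, 80 °C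
Reagents that add atoms: none
Why: Knoevenagel condensation of the enal (as its iminium ion) at C3 of the pyranone should give a 1-oxatriene that closes by oxa-6π electrocyclisation through the C4 oxygen (formal [3+3] annulation), the established way from 4-hydroxy-2-pyranones and this enal to 2,2-dimethylpyrano[4,3-b]pyran-5-ones.

Step 5
Reactants: 8 methyl 3-hydroxybenzoate
Product: 9 methyl 3-(methoxymethoxy)benzoate
Conditions: MOMCl, K2CO3, acetone, 0 °C → rt
Reagents that add atoms: chloromethyl methyl ether (MOMCl), COCCl
Why: Williamson-type O-alkylation of the phenoxide by the reactive α-chloro ether should give the MOM acetal, which is inert to all later basic steps.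

Step 6
Reactants: 7 2,2,7-trimethyl-8-(3-methylbut-2-en-1-yl)-2H,5H-pyrano[4,3-b]pyran-5-one; 9 methyl 3-(methoxymethoxy)benzoate
Product: 12 [5,7-dihydroxy-2,2-dimethyl-8-(3-methylbut-2-en-1-yl)-2H-chromen-6-yl][3-(methoxymethoxy)phenyl]methanone, via acylmethyl pyranopyranone 10 (not isolated), via open-chain triketo ester 11 (not isolated)
Conditions: LDA (2.2 equiv), THF, −78 °C; 9 (1.1 equiv), −78 → 0 °C; then Mg(OMe)2, MeOH, 65 °C; cold 1 M HCl to pH 4
Reagents that add atoms: none
Why: LDA should remove a proton from the C7 methyl group of 7, the only C–H whose anion is conjugated through C7=C8 and C8a=C4a into the lactone carbonyl, and this exocyclic carbanion should be C-acylated by ester 9 (Claisen condensation), which forms the bond between the future C6 of the chromene and the benzophenone carbonyl carbon and gives the enolate of 10, the second equivalent of base being taken up by this more acidic keto pyranone. Magnesium methoxide should then open the lactone at C5 to the magnesium chelate of triketo ester 11, whose doubly activated methylene attacks the new ester carbon in a 6-exo-trig Claisen (Dieckmann-type) closure; loss of methoxide and enolisation give benzene ring A as the chelated acylphloroglucinol, and this irreversible aromatisation drains the pyranone/open-chain equilibrium. The closest known reaction types are the side-chain acylation of 6-methyl-4-alkoxy-2-pyranone anions and the methoxide-mediated isomerisation of 6-(2-oxoalkyl)-2-pyranones to acylphloroglucinols, the laboratory counterpart of the Claisen folding of a tetraketide. No stereocentre is formed. The step needs Claisen instead of aldol folding and a single substitution pattern on ring A: the aldol mode is shut because the chain carbon that would have to attack the aryl ketone (C4a) is fully substituted inside the dimethylpyran ring and could not aromatise, the cis C4a=C8a bond of that ring holds the ester and the diketone side chain within reach, and the positions of the prenyl group (C8) and the pyran oxygen (on C8a) are fixed in 7 before the benzene ring exists.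

Step 7
Reactants: 12 [5,7-dihydroxy-2,2-dimethyl-8-(3-methylbut-2-en-1-yl)-2H-chromen-6-yl][3-(methoxymethoxy)phenyl]methanone
Product: 13 [5,7-dihydroxy-2,2-dimethyl-8-(3-methylbut-2-en-1-yl)-2H-chromen-6-yl](3-hydroxyphenyl)methanone
Conditions: conc. HCl (cat.), MeOH, rt → 40 °C, stopped at full conversion
Reagents that add atoms: none
Why: Acid-catalysed acetal exchange with methanol should free the phenol; dilute HCl in methanol near room temperature is the usual way to remove MOM ethers from ortho-prenylated phenols and should leave the prenyl and chromene double bonds untouched.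

**Compound list**

1 | pentane-2,4-dione (acetylacetone) | CC(=O)CC(C)=O | starting material
2 | 1-bromo-3-methylbut-2-ene (prenyl bromide) | CC(C)=CCBr | starting material
3 | 3-(3-methylbut-2-en-1-yl)pentane-2,4-dione | CC(=O)C(CC=C(C)C)C(C)=O | intermediate
4 | methyl 4-acetyl-7-methyl-3-oxooct-6-enoate | COC(=O)CC(=O)C(CC=C(C)C)C(C)=O | intermediate
5 | 4-hydroxy-6-methyl-5-(3-methylbut-2-en-1-yl)-2H-pyran-2-one | CC1=C(CC=C(C)C)C(O)=CC(=O)O1 | intermediate
6 | 3-methylbut-2-enal | CC(C)=CC=O | starting material
7 | 2,2,7-trimethyl-8-(3-methylbut-2-en-1-yl)-2H,5H-pyrano[4,3-b]pyran-5-one | CC1=C(CC=C(C)C)C2=C(C=CC(C)(C)O2)C(=O)O1 | intermediate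
8 | methyl 3-hydroxybenzoate | COC(=O)c1cccc(O)c1 | starting material
9 | methyl 3-(methoxymethoxy)benzoate | COCOc1cccc(c1)C(=O)OC | intermediate
10 | 7-{2-[3-(methoxymethoxy)phenyl]-2-oxoethyl}-2,2-dimethyl-8-(3-methylbut-2-en-1-yl)-2H,5H-pyrano[4,3-b]pyran-5-one | COCOc1cccc(c1)C(=O)CC1=C(CC=C(C)C)C2=C(C=CC(C)(C)O2)C(=O)O1 | intermediate (not isolated)
11 | methyl 6-{1-[3-(methoxymethoxy)phenyl]-7-methyl-1,3-dioxooct-6-en-4-yl}-2,2-dimethyl-2H-pyran-5-carboxylate | COCOc1cccc(c1)C(=O)CC(=O)C(CC=C(C)C)C1=C(C(=O)OC)C=CC(C)(C)O1 | intermediate (not isolated)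
12 | [5,7-dihydroxy-2,2-dimethyl-8-(3-methylbut-2-en-1-yl)-2H-chromen-6-yl][3-(methoxymethoxy)phenyl]methanone | CC(C)=CCc1c(O)c(C(=O)c2cccc(OCOC)c2)c(O)c2c1OC(C)(C)C=C2 | intermediate
13 | [5,7-dihydroxy-2,2-dimethyl-8-(3-methylbut-2-en-1-yl)-2H-chromen-6-yl](3-hydroxyphenyl)methanone | CC(C)=CCc1c(O)c(C(=O)c2cccc(O)c2)c(O)c2c1OC(C)(C)C=C2 | target

**Step count**

Total steps: 7. Longest linear sequence: 6 (steps 1, 2, 3, 4, 6, 7).

**Steps most likely to fail**

Step 6. The cascade may stall or divert in four ways:
- the amide base or methoxide may attack the pyranone ring before the methyl group is acylated;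
- the stabilised anion may be acylated too slowly by a methyl ester;
- methoxide may cleave the new 1,3-diketone again (retro-Claisen);
- the ring-opened ester may return to the pyranone instead of closing onto carbon.

The fallback sets out from 4 and returns at 12; it makes the same bond on the unmasked chain. The trianion of 4 (LDA, 3.3 equiv, THF, −78 → 0 °C) should be acylated at its terminal methyl carbon by 9 to give methyl 7-[3-(methoxymethoxy)phenyl]-4-(3-methylbut-2-en-1-yl)-3,5,7-trioxoheptanoate F1. KOH in methanol (or Mg(OMe)2) should fold this ester by Claisen condensation to [2,4,6-trihydroxy-3-(3-methylbut-2-en-1-yl)phenyl][3-(methoxymethoxy)phenyl]methanone F2. Condensation of the latter with 6 (ethylenediammonium diacetate cat., toluene, 110 °C) should close the dimethylpyran ring at the free ring carbon through the hydroxyl para to the ketone and reach 12. The isomer closed through an ortho hydroxyl would have to be removed by chromatography.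

Step 7. During acetal cleavage the acid may add the C7 hydroxyl across the prenyl double bond (closure to a dihydropyran) or hydrate and oligomerise the chromene. The fallback sets out from 8 and returns at 13; it replaces the acid-labile group by one removed under neutral conditions. Allyl bromide and K2CO3 in acetone should give methyl 3-(prop-2-en-1-yloxy)benzoate F3. Under the conditions of step 6 with 7 this ester should pass through 2,2-dimethyl-8-(3-methylbut-2-en-1-yl)-7-{2-oxo-2-[3-(prop-2-en-1-yloxy)phenyl]ethyl}-2H,5H-pyrano[4,3-b]pyran-5-one F4 and methyl 2,2-dimethyl-6-{7-methyl-1,3-dioxo-1-[3-(prop-2-en-1-yloxy)phenyl]oct-6-en-4-yl}-2H-pyran-5-carboxylate F5, neither isolated, to [5,7-dihydroxy-2,2-dimethyl-8-(3-methylbut-2-en-1-yl)-2H-chromen-6-yl][3-(prop-2-en-1-yloxy)phenyl]methanone F6. Pd(PPh3)4 (cat.) and morpholine in THF at rt should then transfer the allyl group to the amine and give 13.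

Step 2. Proton transfer from the acidic product to unreacted dianion, O-acylation or double acylation may limit the methoxycarbonylation. The fallback sets out from 2 and returns at 4; it builds the same diketo ester from the ester end. The dianion of commercial methyl acetoacetate (NaH, then n-BuLi, THF, 0 °C) should be alkylated at its terminal carbon by 2 to give methyl 7-methyl-3-oxooct-6-enoate F7. The dianion of this keto ester (LDA, 2.2 equiv, THF, −78 °C) should be acetylated at the same carbon by N-methoxy-N-methylacetamide to give 4.

**Further compounds**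

F1 | step 6 | methyl 7-[3-(methoxymethoxy)phenyl]-4-(3-methylbut-2-en-1-yl)-3,5,7-trioxoheptanoate | COC(=O)CC(=O)C(CC=C(C)C)C(=O)CC(=O)c1cccc(OCOC)c1
F2 | step 6 | [2,4,6-trihydroxy-3-(3-methylbut-2-en-1-yl)phenyl][3-(methoxymethoxy)phenyl]methanone | CC(C)=CCc1c(O)cc(O)c(C(=O)c2cccc(OCOC)c2)c1O
F3 | step 7 | methyl 3-(prop-2-en-1-yloxy)benzoate | C=CCOc1cccc(c1)C(=O)OC
F4 | step 7 | 2,2-dimethyl-8-(3-methylbut-2-en-1-yl)-7-{2-oxo-2-[3-(prop-2-en-1-yloxy)phenyl]ethyl}-2H,5H-pyrano[4,3-b]pyran-5-one | C=CCOc1cccc(c1)C(=O)CC1=C(CC=C(C)C)C2=C(C=CC(C)(C)O2)C(=O)O1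
F5 | step 7 | methyl 2,2-dimethyl-6-{7-methyl-1,3-dioxo-1-[3-(prop-2-en-1-yloxy)phenyl]oct-6-en-4-yl}-2H-pyran-5-carboxylate | C=CCOc1cccc(c1)C(=O)CC(=O)C(CC=C(C)C)C1=C(C(=O)OC)C=CC(C)(C)O1
F6 | step 7 | [5,7-dihydroxy-2,2-dimethyl-8-(3-methylbut-2-en-1-yl)-2H-chromen-6-yl][3-(prop-2-en-1-yloxy)phenyl]methanone | CC(C)=CCc1c(O)c(C(=O)c2cccc(OCC=C)c2)c(O)c2c1OC(C)(C)C=C2
F7 | step 2 | methyl 7-methyl-3-oxooct-6-enoate | COC(=O)CC(=O)CCC=C(C)C
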